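**Retrosynthetic overview**
1. Mollicellin A (30) comes from its ring A isopropyl ether 28 (BCl3). The seven-membered lactone of 28 is closed last, from hydroxy acid 26.
2. 26 comes from diaryl ether 25, made by SNAr of chromanone phenol 15 on fluoro aldehyde ester 24.
3. Key C–C bond: the pyranone ring of 15 is built by an intermolecular crossed aldol condensation of hydroxyacetophenone 9 with acetone, followed by oxa-Michael closure.
4. 9 comes from 3,5-dimethoxytoluene (formylation, Baeyer–Villiger, Friedel–Crafts). 24 comes from 3-fluoro-5-methylphenol (ortho-lithiation/formylation, bromination, Br/Li exchange/acylation).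
5. Ring order: pyranone ring on ring B, then the diaryl ether link, then the seven-membered lactone.

Assumption: Mollicellin A has no stereocentre, so the target is one achiral compound and no stereocontrol is needed.

**Ring B fragment**

Step 1
Reactants: 1 3,5-dimethoxytoluene
Product: 3 2,4-dimethoxy-6-methylbenzaldehyde, via aryl iminium chloride 2 (not isolated)
Conditions: POCl3 (1.2 equiv), DMF, 0 °C to 70 °C; then H2O, rt
Reagents that add atoms: DMF, CN(C)C=O; water, O
Why: Vilsmeier–Haack formylation goes ortho to the methyl and para to a methoxy group (the site between the two methoxy groups is more hindered), and the iminium salt is hydrolysed on work-up.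

Step 2
Reactants: 3 2,4-dimethoxy-6-methylbenzaldehyde
Product: 5 2,4-dimethoxy-6-methylphenol, via aryl formate 4 (not isolated)
Conditions: mCPBA (1.3 equiv), CH2Cl2, 0 °C to rt; then K2CO3 (cat.), MeOH, rt
Reagents that add atoms: mCPBA, OOC(=O)c1cccc(Cl)c1
Why: Baeyer–Villiger (Dakin-type) oxidation, in which the electron-rich aryl group migrates to give the formate, which is then methanolysed to the phenol.

Step 3
Reactants: 5 2,4-dimethoxy-6-methylphenol
Product: 6 1,2,5-trimethoxy-3-methylbenzene
Conditions: MeI (1.5 equiv), K2CO3, acetone, reflux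
Reagents that add atoms: iodomethane, CI
Why: Williamson ether synthesis on the phenoxide protects the air-sensitive phenol before the Lewis-acid steps.

Step 4
Reactants: 6 1,2,5-trimethoxy-3-methylbenzene
Product: 7 1-(2,4,5-trimethoxy-6-methylphenyl)ethanone
Conditions: AcCl (1.1 equiv), AlCl3 (1.2 equiv), CH2Cl2, −10 to 0 °C
Reagents that add atoms: acetyl chloride, CC(Cl)=O
Why: Friedel–Crafts acylation should go to the position ortho to the methyl, ortho to one methoxy and para to another, rather than the more hindered site between two methoxy groups, by analogy with 1,2,4-trimethoxybenzene and 3,5-dimethoxytoluene.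

Step 5
Reactants: 7 1-(2,4,5-trimethoxy-6-methylphenyl)ethanone
Product: 9 1-(2-hydroxy-4,5-dimethoxy-6-methylphenyl)ethanone, via dichloroboron aryloxide 8 (not isolated)
Conditions: BCl3 (1.2 equiv), CH2Cl2, −78 to 0 °C; then H2O
Reagents that add atoms: none
Why: Chelation-controlled Lewis-acid demethylation cleaves only the methoxy group ortho to the ketone, through the six-membered boron chelate.

Step 6 (key step)
Reactants: 9 1-(2-hydroxy-4,5-dimethoxy-6-methylphenyl)ethanone; 10 acetone (tenfold excess)
Product: 13 6,7-dimethoxy-2,2,5-trimethylchroman-4-one, via aldol adduct 11 (not isolated), via enone 12 (not isolated)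
Conditions: pyrrolidine (1.5 equiv), EtOH, reflux, 24 h
Reagents that add atoms: none
Why: Kabbe chromanone synthesis: a pyrrolidine-mediated intermolecular crossed aldol condensation joins the acetyl methyl carbon of 9 to the carbonyl carbon of acetone, and the resulting enone closes by intramolecular oxa-Michael addition of the ortho phenol.

Step 7
Reactants: 13 6,7-dimethoxy-2,2,5-trimethylchroman-4-one
Product: 14 6,7-dihydroxy-2,2,5-trimethylchroman-4-one
Conditions: 48% aq. HBr, AcOH, reflux, N2
Reagents that add atoms: none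
Why: Protic SN2 cleavage of both aryl methyl ethers; any acid-induced opening of the 2,2-dimethylchromanone is reversible and recloses.

Step 8
Reactants: 14 6,7-dihydroxy-2,2,5-trimethylchroman-4-one
Product: 15 7-(allyloxy)-6-hydroxy-2,2,5-trimethylchroman-4-one
Conditions: allyl bromide (1.05 equiv), KHCO3 (1.1 equiv), DMF, 40 °C, N2
Reagents that add atoms: allyl bromide, C=CCBr
Why: Selective Williamson O-alkylation: the 7-hydroxyl is para to the ketone (more acidic) and unhindered, while the 6-hydroxyl is flanked by the 5-methyl group, so the weak base alkylates only O-7.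

**Ring A fragment**

Step 9
Reactants: 16 3-fluoro-5-methylphenol
Product: 17 1-fluoro-3-isopropoxy-5-methylbenzene
Conditions: 2-bromopropane (1.5 equiv), K2CO3, DMF, 60 °C
Reagents that add atoms: 2-bromopropane, CC(C)Br
Why: Williamson ether synthesis installs an isopropyl ether that survives base, organolithium, acid and palladium steps and is later removed by BCl3.

Step 10
Reactants: 17 1-fluoro-3-isopropoxy-5-methylbenzene
Product: 19 2-fluoro-6-isopropoxy-4-methylbenzaldehyde, via aryllithium 18 (not isolated)
Conditions: n-BuLi (1.1 equiv), TMEDA, THF, −78 °C; DMF, −78 °C to rt; then H2O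
Reagents that add atoms: DMF, CN(C)C=O
Why: Directed ortho-metalation occurs at the most acidic ring position, between fluorine and the alkoxy group, and DMF formylates the aryllithium.

Step 11
Reactants: 19 2-fluoro-6-isopropoxy-4-methylbenzaldehyde
Product: 20 3-bromo-2-fluoro-6-isopropoxy-4-methylbenzaldehyde
Conditions: NBS (1.05 equiv), DMF, 0 °C to rt, dark
Reagents that add atoms: N-bromosuccinimide, O=C1CCC(=O)N1Br
Why: Electrophilic aromatic bromination goes para to the isopropoxy group (and meta to the formyl), as in the bromination of 3-fluoroanisole.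

Step 12
Reactants: 20 3-bromo-2-fluoro-6-isopropoxy-4-methylbenzaldehyde
Product: 21 2-(3-bromo-2-fluoro-6-isopropoxy-4-methylphenyl)-1,3-dioxolane
Conditions: ethylene glycol (3 equiv), TsOH (cat.), toluene, reflux, Dean–Stark
Reagents that add atoms: ethylene glycol, OCCO
Why: Acid-catalysed acetalisation with azeotropic water removal masks the aldehyde against the organolithium chemistry of the next step.

Step 13
Reactants: 21 2-(3-bromo-2-fluoro-6-isopropoxy-4-methylphenyl)-1,3-dioxolane
Product: 23 allyl 3-(1,3-dioxolan-2-yl)-2-fluoro-4-isopropoxy-6-methylbenzoate, via aryllithium 22 (not isolated)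
Conditions: n-BuLi (1.05 equiv), THF, −78 °C, 15 min; then added to allyl chloroformate (2 equiv), THF, −78 °C to rt
Reagents that add atoms: allyl chloroformate, C=CCOC(Cl)=O
Why: Bromine–lithium exchange is fast at −78 °C, where the ortho-fluoro aryllithium does not eliminate LiF, and inverse addition to the chloroformate gives the ester by acyl substitution without over-addition.

Step 14
Reactants: 23 allyl 3-(1,3-dioxolan-2-yl)-2-fluoro-4-isopropoxy-6-methylbenzoate
Product: 24 allyl 2-fluoro-3-formyl-4-isopropoxy-6-methylbenzoate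
Conditions: 1 M aq. HCl, THF, rt
Reagents that add atoms: water, O
Why: Mild acid-catalysed acetal hydrolysis frees the aldehyde without touching the allyl ester, the aryl fluoride or the isopropyl ether.

**Coupling and endgame**

Step 15
Reactants: 15 7-(allyloxy)-6-hydroxy-2,2,5-trimethylchroman-4-one; 24 allyl 2-fluoro-3-formyl-4-isopropoxy-6-methylbenzoate
Product: 25 allyl 2-{[7-(allyloxy)-2,2,5-trimethyl-4-oxochroman-6-yl]oxy}-3-formyl-4-isopropoxy-6-methylbenzoate
Conditions: K2CO3 (1.5 equiv), DMF, 70 °C, N2
Reagents that add atoms: none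
Why: SNAr (addition–elimination): the fluoride is activated by the ortho formyl and ortho ester groups, and only the 6-hydroxyl of 15 is free, which fixes the ether regiochemistry.

Step 16
Reactants: 25 allyl 2-{[7-(allyloxy)-2,2,5-trimethyl-4-oxochroman-6-yl]oxy}-3-formyl-4-isopropoxy-6-methylbenzoate
Product: 26 3-formyl-2-[(7-hydroxy-2,2,5-trimethyl-4-oxochroman-6-yl)oxy]-4-isopropoxy-6-methylbenzoic acid
Conditions: Pd(PPh3)4 (5 mol %), morpholine (10 equiv), THF, rt; then dilute HCl work-up
Reagents that add atoms: none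
Why: Tsuji–Trost deallylation: zerovalent palladium ionises both the allyl ester and the allyl aryl ether, and morpholine traps the allyl groups; cleavage at the allyl carbon is insensitive to the hindrance around the carboxyl group.

Step 17
Reactants: 26 3-formyl-2-[(7-hydroxy-2,2,5-trimethyl-4-oxochroman-6-yl)oxy]-4-isopropoxy-6-methylbenzoic acid
Product: 28 O-isopropyl mollicellin A (the depsidone with the ring A hydroxyl still as its isopropyl ether), via mixed trifluoroacetic anhydride 27 (not isolated)
Conditions: (CF3CO)2O (2 equiv), toluene, 0 °C to rt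
Reagents that add atoms: none
Why: Lactonisation through the mixed anhydride activates the hindered benzoic acid, and the neighbouring 7-hydroxyl closes the seven-membered depsidone lactone intramolecularly.

Step 18
Reactants: 28 O-isopropyl mollicellin A
Product: 30 Mollicellin A, via dichloroboron aryloxide 29 (not isolated)
Conditions: BCl3 (3 equiv), CH2Cl2, −78 to 0 °C; then H2O
Reagents that add atoms: none
Why: Lewis-acid dealkylation: BCl3 cleaves the isopropyl aryl ether, assisted by chelation to the ortho formyl group, under conditions that spare the aryl lactone and the chromanone.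

**Compound list**
1 | 3,5-dimethoxytoluene | Cc1cc(OC)cc(OC)c1 | starting material
2 | [(2,4-dimethoxy-6-methylphenyl)methylidene]dimethyliminium chloride (not isolated) | C[N+](C)=Cc1c(C)cc(OC)cc1OC.[Cl-] | intermediate
3 | 2,4-dimethoxy-6-methylbenzaldehyde | Cc1cc(OC)cc(OC)c1C=O | intermediate
4 | 2,4-dimethoxy-6-methylphenyl formate (not isolated) | Cc1cc(OC)cc(OC)c1OC=O | intermediate
5 | 2,4-dimethoxy-6-methylphenol | Cc1cc(OC)cc(OC)c1O | intermediate
6 | 1,2,5-trimethoxy-3-methylbenzene | Cc1cc(OC)cc(OC)c1OC | intermediate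
7 | 1-(2,4,5-trimethoxy-6-methylphenyl)ethanone | CC(=O)c1c(C)c(OC)c(OC)cc1OC | intermediate
8 | 2-acetyl-4,5-dimethoxy-3-methylphenoxy(dichloro)borane (not isolated) | CC(=O)c1c(C)c(OC)c(OC)cc1OB(Cl)Cl | intermediate
9 | 1-(2-hydroxy-4,5-dimethoxy-6-methylphenyl)ethanone | CC(=O)c1c(C)c(OC)c(OC)cc1O | intermediate
10 | acetone | CC(C)=O | starting material
11 | 3-hydroxy-1-(2-hydroxy-4,5-dimethoxy-6-methylphenyl)-3-methylbutan-1-one (not isolated) | CC(C)(O)CC(=O)c1c(C)c(OC)c(OC)cc1O | intermediate
12 | 1-(2-hydroxy-4,5-dimethoxy-6-methylphenyl)-3-methylbut-2-en-1-one (not isolated) | CC(C)=CC(=O)c1c(C)c(OC)c(OC)cc1O | intermediate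
13 | 6,7-dimethoxy-2,2,5-trimethylchroman-4-one | Cc1c(OC)c(OC)cc2OC(C)(C)CC(=O)c12 | intermediate
14 | 6,7-dihydroxy-2,2,5-trimethylchroman-4-one | Cc1c(O)c(O)cc2OC(C)(C)CC(=O)c12 | intermediate
15 | 7-(allyloxy)-6-hydroxy-2,2,5-trimethylchroman-4-one | Cc1c(O)c(OCC=C)cc2OC(C)(C)CC(=O)c12 | intermediate
16 | 3-fluoro-5-methylphenol | Cc1cc(O)cc(F)c1 | starting material
17 | 1-fluoro-3-isopropoxy-5-methylbenzene | Cc1cc(F)cc(OC(C)C)c1 | intermediate
18 | (2-fluoro-6-isopropoxy-4-methylphenyl)lithium (not isolated) | [Li]c1c(F)cc(C)cc1OC(C)C | intermediate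
19 | 2-fluoro-6-isopropoxy-4-methylbenzaldehyde | Cc1cc(F)c(C=O)c(OC(C)C)c1 | intermediate
20 | 3-bromo-2-fluoro-6-isopropoxy-4-methylbenzaldehyde | Cc1cc(OC(C)C)c(C=O)c(F)c1Br | intermediate
21 | 2-(3-bromo-2-fluoro-6-isopropoxy-4-methylphenyl)-1,3-dioxolane | Cc1cc(OC(C)C)c(C2OCCO2)c(F)c1Br | intermediate
22 | [3-(1,3-dioxolan-2-yl)-2-fluoro-4-isopropoxy-6-methylphenyl]lithium (not isolated) | [Li]c1c(C)cc(OC(C)C)c(C2OCCO2)c1F | intermediate
23 | allyl 3-(1,3-dioxolan-2-yl)-2-fluoro-4-isopropoxy-6-methylbenzoate | Cc1cc(OC(C)C)c(C2OCCO2)c(F)c1C(=O)OCC=C | intermediate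
24 | allyl 2-fluoro-3-formyl-4-isopropoxy-6-methylbenzoate | Cc1cc(OC(C)C)c(C=O)c(F)c1C(=O)OCC=C | intermediate
25 | allyl 2-{[7-(allyloxy)-2,2,5-trimethyl-4-oxochroman-6-yl]oxy}-3-formyl-4-isopropoxy-6-methylbenzoate | Cc1cc(OC(C)C)c(C=O)c(Oc2c(C)c3C(=O)CC(C)(C)Oc3cc2OCC=C)c1C(=O)OCC=C | intermediate
26 | 3-formyl-2-[(7-hydroxy-2,2,5-trimethyl-4-oxochroman-6-yl)oxy]-4-isopropoxy-6-methylbenzoic acid | Cc1cc(OC(C)C)c(C=O)c(Oc2c(C)c3C(=O)CC(C)(C)Oc3cc2O)c1C(=O)O | intermediate
27 | mixed anhydride of acid 26 with trifluoroacetic acid (not isolated) | Cc1cc(OC(C)C)c(C=O)c(Oc2c(C)c3C(=O)CC(C)(C)Oc3cc2O)c1C(=O)OC(=O)C(F)(F)F | intermediate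
28 | O-isopropyl mollicellin A (depsidone, ring A isopropyl ether) | Cc1cc(OC(C)C)c(C=O)c2c1C(=O)Oc1cc3c(c(C)c1O2)C(=O)CC(C)(C)O3 | intermediate
29 | dichloroboron aryloxide of mollicellin A (not isolated) | Cc1cc(OB(Cl)Cl)c(C=O)c2c1C(=O)Oc1cc3c(c(C)c1O2)C(=O)CC(C)(C)O3 | intermediate
30 | Mollicellin A | Cc1cc(O)c(C=O)c2c1C(=O)Oc1cc3c(c(C)c1O2)C(=O)CC(C)(C)O3 | target

**Totals**
Total step count: 18. Longest linear sequence: 12 steps (steps 1–8, then 15–18); the ring A branch is steps 9–14.

**Three steps most likely to fail**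

Step 15 (SNAr to a diaryl ether with four ortho substituents; the free formyl group could also condense with the chromanone methylene). The fallback brings in the carboxyl carbon only after the ether bond is made. It sets out from bromo aldehyde 20 and phenol 15. Cs2CO3 in DMSO at 80 °C displaces the fluoride of 20, which is still activated by the ortho formyl group and carries the smaller bromine in place of the ester, to give 3-bromo-2-{[7-(allyloxy)-2,2,5-trimethyl-4-oxochroman-6-yl]oxy}-6-isopropoxy-4-methylbenzaldehyde F1. Pd(PPh3)4 and morpholine in THF then remove the allyl ether to give 3-bromo-2-[(7-hydroxy-2,2,5-trimethyl-4-oxochroman-6-yl)oxy]-6-isopropoxy-4-methylbenzaldehyde F2. A carbonylative lactonisation (Pd(OAc)2, Xantphos, CO 1 atm, Et3N, toluene, 100 °C) inserts CO into the C–Br bond and traps the acylpalladium with the neighbouring phenol, returning to the route at 28.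

Step 4 (regiochemistry of the Friedel–Crafts acylation of 6). The fallback places the acetyl group first and the oxygen second, with both positions fixed by precedent. It sets out from 1. AcCl/AlCl3 in CH2Cl2 at 0 °C gives 1-(2,4-dimethoxy-6-methylphenyl)ethanone F3, the established site of acylation of 3,5-dimethoxytoluene. BCl3 at −78 to 0 °C cleaves the chelated methoxy group to give 1-(2-hydroxy-4-methoxy-6-methylphenyl)ethanone F4. Elbs persulfate oxidation (K2S2O8, aq. KOH, 0 °C to rt) introduces oxygen strictly para to the phenol, giving potassium 3-acetyl-4-hydroxy-6-methoxy-2-methylphenyl sulfate F5. Hot dilute HCl hydrolyses this to 1-(2,5-dihydroxy-4-methoxy-6-methylphenyl)ethanone F6. MeI (1.0 equiv) and K2CO3 in acetone methylate only the non-chelated 5-hydroxyl, returning to the route at 9.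

Step 13 (ortho-fluoro aryllithium: possible LiF loss to an aryne, or over-addition to the chloroformate). The fallback replaces the organolithium by a palladium-catalysed carbonylation, which also makes steps 12 and 14 unnecessary. It sets out from 20. Hydroxycarbonylation (Pd(OAc)2, Xantphos, CO 1 atm, Et3N, dioxane/H2O, 90 °C) tolerates the free aldehyde and gives 2-fluoro-3-formyl-4-isopropoxy-6-methylbenzoic acid F7. Allyl bromide and KHCO3 in DMF at rt alkylate the hindered carboxylate at oxygen, returning to the route at 24.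

**Further compounds**
F1 | step 15 | 3-bromo-2-{[7-(allyloxy)-2,2,5-trimethyl-4-oxochroman-6-yl]oxy}-6-isopropoxy-4-methylbenzaldehyde | Cc1cc(OC(C)C)c(C=O)c(Oc2c(C)c3C(=O)CC(C)(C)Oc3cc2OCC=C)c1Br
F2 | step 15 | 3-bromo-2-[(7-hydroxy-2,2,5-trimethyl-4-oxochroman-6-yl)oxy]-6-isopropoxy-4-methylbenzaldehyde | Cc1cc(OC(C)C)c(C=O)c(Oc2c(C)c3C(=O)CC(C)(C)Oc3cc2O)c1Br
F3 | step 4 | 1-(2,4-dimethoxy-6-methylphenyl)ethanone | CC(=O)c1c(C)cc(OC)cc1OC
F4 | step 4 | 1-(2-hydroxy-4-methoxy-6-methylphenyl)ethanone | CC(=O)c1c(C)cc(OC)cc1O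
F5 | step 4 | potassium 3-acetyl-4-hydroxy-6-methoxy-2-methylphenyl sulfate | CC(=O)c1c(C)c(OS(=O)(=O)[O-])c(OC)cc1O.[K+]
F6 | step 4 | 1-(2,5-dihydroxy-4-methoxy-6-methylphenyl)ethanone | CC(=O)c1c(C)c(O)c(OC)cc1O
F7 | step 13 | 2-fluoro-3-formyl-4-isopropoxy-6-methylbenzoic acid | Cc1cc(OC(C)C)c(C=O)c(F)c1C(=O)O
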